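**Strategy.** The decalin is disconnected at C9–C10 (ring B) and C4–C5 (ring A), drimane numbering, back to an open-chain aryl farnesyl epoxide. One Lewis-acid-triggered epoxy-polyene cascade opens the oxirane at C4, closes ring A and then ring B, and ends by proton loss to C7=C8. It exploits the head-to-tail 1,5-diene pattern behind the methyl-bearing C10 and C8 and the all-anti array C4/C5/C10/C9: the two oxirane stereocentres, set by Sharpless epoxidation of the terminal E-allylic alcohol, are relayed through E,E-alkene geometry to four ring stereocentres. The C3 hydroxyl is then removed and the arene is advanced to the epoxy-enone ring.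

Key step: step 6

Remark on the chemistry: the oxirane is treated as a functional group placed on the finished carbocyclic skeleton (arene-derived six-membered ring, ring A, ring B). Drimane numbering is used for the decalin (ring A = C1–C5, C10; ring B = C5–C10; C11 = the CH2 link to the oxygenated ring).

Step 1
Reactants: 1 4-methoxy-3-methylphenol; 2 (2E,6E)-farnesyl bromide
Product: 4 4-methoxy-5-methyl-2-[(2E,6E)-3,7,11-trimethyldodeca-2,6,10-trien-1-yl]phenol, via sodium 4-methoxy-3-methylphenoxide 3 (not isolated)
Conditions: NaH, toluene, 0 °C to rt; then 2, rt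
Reagents that add atoms: none
Why: Ortho-C-allylation of a sodium phenoxide in a non-polar solvent (the tight ion pair blocks oxygen) should give SN2 attack by the unhindered ortho carbon, para to the methyl group, on the primary allylic bromide with both E alkenes retained; no stereocentre is formed.

Step 2
Reactants: 4 the C-farnesyl phenol
Product: 5 4-methoxy-5-methyl-2-[(2E,6E)-farnesyl]phenyl pivalate
Conditions: t-BuCOCl, Et3N, 4-(dimethylamino)pyridine (cat.), CH2Cl2, 0 °C to rt
Reagents that add atoms: pivaloyl chloride CC(C)(C)C(Cl)=O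
Why: Acylation of the phenol masks the oxygen against oxidation and cation capture and lowers the nucleophilicity of the arene for the cyclization.

Step 3
Reactants: 5 the aryl pivalate
Product: 6 2-[(2E,6E,10E)-12-hydroxy-3,7,11-trimethyldodeca-2,6,10-trien-1-yl]-4-methoxy-5-methylphenyl pivalate
Conditions: SeO2 (cat.), t-BuOOH, salicylic acid (cat.), CH2Cl2, 0 °C to rt
Reagents that add atoms: selenium dioxide O=[Se]=O (oxygen donor, catalytic); tert-butyl hydroperoxide CC(C)(C)OO (terminal oxidant that restores it)
Why: Catalytic SeO2 allylic oxidation (ene reaction then [2,3]-sigmatropic shift) should oxidise the E-methyl group of the terminal, most accessible trisubstituted alkene to the E-allylic alcohol, leaving the ester and the internal alkenes.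

Step 4
Reactants: 6 the E-allylic alcohol
Product: 7 (10S,11S)-10,11-epoxide of 6 (both oxirane carbons S; chain numbering)
Conditions: Ti(OiPr)4 (cat.), L-(+)-diethyl tartrate (cat.), t-BuOOH, 4 Å molecular sieves, CH2Cl2, −20 °C
Reagents that add atoms: tert-butyl hydroperoxide CC(C)(C)OO
Why: Sharpless asymmetric epoxidation; the titanium tartrate binds the allylic hydroxyl, so only the terminal alkene reacts, and the L-(+)-tartrate sets both oxirane stereocentres.

Step 5
Reactants: 7 the epoxy alcohol
Product: 8 tert-butyldimethylsilyl ether of 7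
Conditions: t-BuMe2SiCl, imidazole, DMF, 0 °C to rt
Reagents that add atoms: tert-butyldimethylsilyl chloride CC(C)(C)[Si](C)(C)Cl
Why: Standard silylation of the primary alcohol; the bulky silyl ether keeps this oxygen from chelating the Lewis acid in step 6 and survives to the last step.

Step 6
Reactants: 8 the epoxy silyl ether
Product: 9 11-aryl-3β-hydroxy-drim-7-ene (trans-decalin; 3β-OH; 4α-CH2OSiMe2t-Bu and 4β-CH3; 5α-H; C7=C8; 9β-CH2Ar; 10β-CH3; Ar = 4-methoxy-5-methyl-2-pivaloyloxyphenyl)
Conditions: MeAlCl2 (3 equiv), CH2Cl2, −78 °C; aq. NaHCO3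
Reagents that add atoms: none
Why: MeAlCl2 coordinates the oxirane oxygen, C5 of the E C5=C10 alkene attacks the tertiary carbon C4 from the backside (ring A, 6-endo at the oxirane and at the alkene), the developing C10 cation is captured by C9 of the E C8=C9 alkene (ring B, 6-endo-trig), and the C8 cation loses the axial C7 proton to give C7=C8. The closest known reaction type is the Lewis-acid-promoted epoxy-polyene cyclization of oxidosqualene-like substrates, including oxiranes that carry a protected hydroxymethyl group. C3 keeps its oxirane configuration (3β-OH) and C4 is inverted, so the E-derived silyloxymethyl branch becomes equatorial 4α and the methyl axial 4β. C5 and C10 arise from anti addition across the E alkene in a chair-chair array (trans fusion, 5α-H, 10β-methyl), and C9 from the E geometry of C8=C9, which places the arylmethyl arm equatorial (9β). The step needs opening at C4 and not at C3 (secured by the tertiary centre and the non-chelating silyl ether), proton loss from C7 and not from the C8 methyl (the axial C7–H is aligned with the empty orbital, and MeAlCl2 consumes the proton as methane so the kinetic alkene is not re-protonated), and no capture of the C8 cation by the arene or its oxygen (the pivalate lowers ring nucleophilicity and masks the oxygen).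

Step 7
Reactants: 9 the 3β-alcohol
Product: 10 O-(3β-yl) 1H-imidazole-1-carbothioate of 9
Conditions: 1,1'-thiocarbonyldiimidazole, 4-(dimethylamino)pyridine (cat.), toluene, 90 °C
Reagents that add atoms: 1,1'-thiocarbonyldiimidazole S=C(n1ccnc1)n1ccnc1
Why: Thioacylation of the equatorial secondary hydroxyl under neutral conditions (no alkoxide, so no silyl migration) gives the radical-labile thiocarbonyl derivative.

Step 8
Reactants: 10 the thiocarbonyl imidazolide
Product: 11 11-aryl-drim-7-ene (3-deoxy; 4α-CH2OSiMe2t-Bu; aryl pivalate unchanged)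
Conditions: Bu3SnH, azobisisobutyronitrile, toluene, 100 °C
Reagents that add atoms: none
Why: Barton–McCombie deoxygenation; stannyl radical addition to C=S and β-scission give the secondary C3 radical, which Bu3SnH reduces, deleting the C3 stereocentre while all others stay remote from the radical.

Step 9
Reactants: 11 the aryl pivalate
Product: 13 4,4-dimethoxy-5-methyl-2-(drim-7-en-11-yl)cyclohexa-2,5-dien-1-one (quinone monoketal; 4α-CH2OSiMe2t-Bu on the decalin), via sodium phenoxide 12 (not isolated)
Conditions: NaOMe, MeOH–THF, rt; then PhI(OAc)2, 0 °C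
Reagents that add atoms: methanol CO
Why: Methanolysis frees the phenoxide, and oxidative dearomatization with PhI(OAc)2 lets methanol add para, at the methoxy-bearing carbon, which fixes the carbonyl beside the carbon that carries the decalin arm.

Step 10
Reactants: 13 the quinone monoketal
Product: 14 (1R,6S)-5,5-dimethoxy-4-methyl-1-(drim-7-en-11-yl)-7-oxabicyclo[4.1.0]hept-3-en-2-one (epoxy ketone; 4α-CH2OSiMe2t-Bu on the decalin)
Conditions: t-BuOOH, aq. NaOH, N-benzylcinchoninium or N-benzylcinchonidinium chloride (cat., whichever pseudoenantiomer gives 14), toluene, 0 °C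
Reagents that add atoms: tert-butyl hydroperoxide CC(C)(C)OO
Why: Weitz–Scheffer nucleophilic epoxidation under chiral phase-transfer catalysis; the peroxide anion should add to the unsubstituted β-carbon and not to the methyl-bearing one, and the chiral ammonium ion pair is relied on for the face, so both oxirane carbons are set in one ring closure (the other diastereomer, if formed, is separable because the decalin is enantiopure).

Step 11
Reactants: 14 the epoxy ketone
Product: 15 (1S,2R,6S)-5,5-dimethoxy-4-methyl-1-(drim-7-en-11-yl)-7-oxabicyclo[4.1.0]hept-3-en-2-ol (hydroxyl trans to the oxirane oxygen)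
Conditions: i-Bu2AlH, THF, −78 °C
Reagents that add atoms: none
Why: 1,2-Reduction of the enone carbonyl; aluminium coordinated to the oxirane oxygen should deliver hydride from that face, which is also the face not shielded by the decalin arm on the adjacent carbon, giving the trans epoxy alcohol.

Step 12
Reactants: 15 the epoxy alcohol ketal
Product: 16 epoxypholamin B, (1S,5R,6S)-5-hydroxy-6-{[(1S,4aR,5R,8aR)-5-(hydroxymethyl)-2,5,8a-trimethyl-1,4,4a,5,6,7,8,8a-octahydronaphthalen-1-yl]methyl}-3-methyl-7-oxabicyclo[4.1.0]hept-3-en-2-one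
Conditions: aq. HF (48%), MeCN, 0 °C to rt
Reagents that add atoms: water O
Why: Aqueous HF should cleave the primary silyl ether and hydrolyse the dimethyl ketal to the enone in one operation, under acid mild enough for the epoxy ketone, the allylic alcohol and the trisubstituted alkene.

**Compound list**

1 | 4-methoxy-3-methylphenol | COc1ccc(O)cc1C | starting material
2 | (2E,6E)-farnesyl bromide | CC(C)=CCC/C(C)=C/CC/C(C)=C/CBr | starting material
3 | sodium 4-methoxy-3-methylphenoxide | COc1ccc([O-])cc1C.[Na+] | intermediate
4 | 4-methoxy-5-methyl-2-[(2E,6E)-farnesyl]phenol | COc1cc(C/C=C(\C)CC/C=C(\C)CCC=C(C)C)c(O)cc1C | intermediate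
5 | 4-methoxy-5-methyl-2-[(2E,6E)-farnesyl]phenyl pivalate | COc1cc(C/C=C(\C)CC/C=C(\C)CCC=C(C)C)c(OC(=O)C(C)(C)C)cc1C | intermediate
6 | 2-[(2E,6E,10E)-12-hydroxyfarnesyl]-4-methoxy-5-methylphenyl pivalate | COc1cc(C/C=C(\C)CC/C=C(\C)CC/C=C(\C)CO)c(OC(=O)C(C)(C)C)cc1C | intermediate
7 | (10S,11S)-10,11-epoxide of 6 | COc1cc(C/C=C(\C)CC/C=C(\C)CC[C@@H]2O[C@@]2(C)CO)c(OC(=O)C(C)(C)C)cc1C | intermediate
8 | tert-butyldimethylsilyl ether of 7 | COc1cc(C/C=C(\C)CC/C=C(\C)CC[C@@H]2O[C@@]2(C)CO[Si](C)(C)C(C)(C)C)c(OC(=O)C(C)(C)C)cc1C | intermediate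
9 | 11-aryl-3β-hydroxy-drim-7-ene (4α-CH2OSiMe2t-Bu, 4β-CH3, 5α-H, 9β-CH2Ar, 10β-CH3; Ar = 4-methoxy-5-methyl-2-pivaloyloxyphenyl) | COc1cc(C[C@H]2C(C)=CC[C@H]3[C@](C)(CO[Si](C)(C)C(C)(C)C)[C@@H](O)CC[C@]23C)c(OC(=O)C(C)(C)C)cc1C | intermediate
10 | O-(3β-yl) imidazole-1-carbothioate of 9 | COc1cc(C[C@H]2C(C)=CC[C@H]3[C@](C)(CO[Si](C)(C)C(C)(C)C)[C@@H](OC(=S)n4ccnc4)CC[C@]23C)c(OC(=O)C(C)(C)C)cc1C | intermediate
11 | 3-deoxy compound, 11-aryl-drim-7-ene with 4α-CH2OSiMe2t-Bu (aryl pivalate) | COc1cc(C[C@H]2C(C)=CC[C@H]3[C@](C)(CO[Si](C)(C)C(C)(C)C)CCC[C@]23C)c(OC(=O)C(C)(C)C)cc1C | intermediate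
12 | sodium phenoxide from 11 | COc1cc(C[C@H]2C(C)=CC[C@H]3[C@](C)(CO[Si](C)(C)C(C)(C)C)CCC[C@]23C)c([O-])cc1C.[Na+] | intermediate
13 | 4,4-dimethoxy-5-methyl-2-(drim-7-en-11-yl)cyclohexa-2,5-dien-1-one (4α-CH2OSiMe2t-Bu) | COC1(OC)C=C(C[C@H]2C(C)=CC[C@H]3[C@](C)(CO[Si](C)(C)C(C)(C)C)CCC[C@]23C)C(=O)C=C1C | intermediate
14 | (1R,6S)-epoxy ketone of 13 | CC1=CC(=O)[C@]2(C[C@H]3C(C)=CC[C@H]4[C@](C)(CO[Si](C)(C)C(C)(C)C)CCC[C@]34C)O[C@@H]2C1(OC)OC | intermediate
15 | (1S,2R,6S)-trans-epoxy alcohol (dimethyl ketal, silyl ether) | CC1=C[C@@H](O)[C@]2(C[C@H]3C(C)=CC[C@H]4[C@](C)(CO[Si](C)(C)C(C)(C)C)CCC[C@]34C)O[C@@H]2C1(OC)OC | intermediate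
16 | epoxypholamin B | CC1=C[C@@H](O)[C@]2(C[C@H]3C(C)=CC[C@H]4[C@](C)(CO)CCC[C@]34C)O[C@@H]2C1=O | target

Total step count: 12. Longest linear sequence: 12 steps (from 1).

**Steps most likely to fail**

Step 6 (key step). The cascade may go astray in three ways: the C8 cation may lose a proton from its methyl group (exocyclic alkene) or be captured by the arene, or the oxirane may open at C3 or rearrange to a carbonyl compound before the alkene engages. The fallback sets out from 8 and replaces the cationic cascade by a radical one. Cp2TiCl2 (cat.), Mn dust and 2,4,6-collidine hydrochloride in THF generate Cp2TiCl (trivalent titanium), which opens the oxirane homolytically to the tertiary C4 radical. Two 6-endo radical closures and titanium-mediated hydrogen loss should then give the exocyclic alkene isomer F1 (3β-hydroxy-drim-8(12)-ene with the same substituents), with no cation for the arene to trap. Isomerization of the exocyclic alkene into the ring at the less hindered C7 side (RhCl3·3H2O, EtOH, 70 °C) comes back to the route at 9.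

Step 10. Facial selectivity of the peroxide addition may be poor, since the decalin stereocentres are remote and the matched catalyst sense is not known in advance. The fallback sets out from 13 and uses auxiliary control. Ketal exchange with the enantiomer of threo-hydrobenzoin that leads to F3 (pyridinium p-toluenesulfonate, benzene, reflux) should give the C2-symmetric dioxolane dienone F2. One phenyl group of F2 covers the upper face of the β-carbon next to the spiro centre, so t-BuOOH with 1,8-diazabicyclo[5.4.0]undec-7-ene in CH2Cl2 should add from the open face and give the epoxy ketone F3. Reduction with i-Bu2AlH as in step 11 gives the trans epoxy alcohol F4, and acid hydrolysis (aq. HF, MeCN, longer time for the dioxolane) removes the auxiliary and the silyl ether and comes back at 16.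

Step 11. Hydride may enter from the face opposite the oxirane and give the cis epoxy alcohol. The fallback sets out from 14. That cis isomer, the C2 epimer F5, is then made on purpose with an external hydride (LiBHEt3, THF, −78 °C) and inverted by Mitsunobu reaction (4-nitrobenzoic acid, PPh3, diisopropyl azodicarboxylate, THF) to the 4-nitrobenzoate F6, which has the trans configuration. Methanolysis (K2CO3, MeOH) at the base-stable ketal stage comes back to the route at 15.

**Further compounds**

F1 | step 6 | 11-aryl-3β-hydroxy-drim-8(12)-ene (exocyclic alkene isomer of 9) | COc1cc(C[C@H]2C(=C)CC[C@H]3[C@](C)(CO[Si](C)(C)C(C)(C)C)[C@@H](O)CC[C@]23C)c(OC(=O)C(C)(C)C)cc1C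
F2 | step 10 | threo-hydrobenzoin ketal analogue of 13 (one enantiomer of the auxiliary, drawn without its configuration in F2–F4) | CC1=CC(=O)C(C[C@H]4C(C)=CC[C@H]5[C@](C)(CO[Si](C)(C)C(C)(C)C)CCC[C@]45C)=CC13OC(c6ccccc6)C(c6ccccc6)O3
F3 | step 10 | epoxy ketone with threo-hydrobenzoin ketal | CC1=CC(=O)[C@]2(C[C@H]4C(C)=CC[C@H]5[C@](C)(CO[Si](C)(C)C(C)(C)C)CCC[C@]45C)O[C@@H]2C13OC(c6ccccc6)C(c6ccccc6)O3
F4 | step 10 | trans epoxy alcohol with threo-hydrobenzoin ketal | CC1=C[C@@H](O)[C@]2(C[C@H]4C(C)=CC[C@H]5[C@](C)(CO[Si](C)(C)C(C)(C)C)CCC[C@]45C)O[C@@H]2C13OC(c6ccccc6)C(c6ccccc6)O3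
F5 | step 11 | cis epoxy alcohol (carbinol epimer of 15) | CC1=C[C@H](O)[C@]2(C[C@H]3C(C)=CC[C@H]4[C@](C)(CO[Si](C)(C)C(C)(C)C)CCC[C@]34C)O[C@@H]2C1(OC)OC
F6 | step 11 | 4-nitrobenzoate of 15 | CC1=C[C@@H](OC(=O)c5ccc(cc5)[N+](=O)[O-])[C@]2(C[C@H]3C(C)=CC[C@H]4[C@](C)(CO[Si](C)(C)C(C)(C)C)CCC[C@]34C)O[C@@H]2C1(OC)OC
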